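**Strategy**

The route rests on cutting ring C of the middle epicatechin unit at two bonds: the aryl ether bond from pyran oxygen O1 to ring-A carbon C8a and the C4–C4a bond. Both are formed in one operation when 3,5-bis(benzyloxy)benzyne is annulated onto a sodium epoxy alkoxide: O1 adds to the aryne and the aryl anion opens the trans-epoxide at C4 with inversion. The precursor is an acyclic threo epoxy alcohol whose C4 carries C6 of the protected catechin unit, so the 4→6 linkage is fixed by an aldol condensation. The feature exploited is that C8a and C4a are adjacent carbons of a phloroglucinol-type ring A, the two termini of an aryne. The top unit is attached afterwards at C8.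

Key step: step 12

Remark on the chemistry: 3,5-bis(benzyloxy)phenol and 1-[3,4-bis(benzyloxy)phenyl]ethanone are taken as commercial building blocks. All phenols are carried as benzyl ethers, and the bromine at C8 of the catechin unit is a blocking group that leaves in the last step.

**Route**

Step 1
Reactants: 1 (−)-epicatechin
Product: 2 5,7,3',4'-tetra-O-benzyl-(−)-epicatechin
Conditions: BnBr, K2CO3, DMF, rt
Reagents that add atoms: benzyl bromide, BrCc1ccccc1
Why: Williamson etherification in which K2CO3 deprotonates only the four phenols, so the secondary 3-OH stays free and no stereocenter is touched.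

Step 2
Reactants: 2 5,7,3',4'-tetra-O-benzyl-(−)-epicatechin
Product: 3 (2R,3R,4S)-5,7,3',4'-tetra-O-benzyl-4-(2-ethoxyethoxy)flavan-3-ol
Conditions: DDQ, 2-ethoxyethanol, CH2Cl2, rt
Reagents that add atoms: 2-ethoxyethanol, CCOCCO
Why: DDQ benzylic oxidation, in which hydride abstraction from C4 gives a cation stabilised by the three oxygens of ring A that the alcohol should trap trans to the axial 3-OH, setting the 4β ether.

Step 3
Reactants: 4 (+)-catechin
Product: 5 3,5,7,3',4'-penta-O-benzyl-(+)-catechin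
Conditions: NaH, BnBr, DMF, 0 °C → rt
Reagents that add atoms: benzyl bromide, BrCc1ccccc1
Why: Williamson etherification in which NaH deprotonates the four phenols and the secondary 3-OH so that all five oxygens are benzylated, low temperature and excess benzyl bromide keeping the phenoxides from opening ring C.

Step 4
Reactants: 5 3,5,7,3',4'-penta-O-benzyl-(+)-catechin
Product: 6 8-bromo-3,5,7,3',4'-penta-O-benzyl-(+)-catechin
Conditions: NBS, CH2Cl2, −78 °C → rt
Reagents that add atoms: N-bromosuccinimide, O=C1CCC(=O)N1Br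
Why: electrophilic aromatic bromination, in which C8 next to the tied-back ring oxygen O1 is the more accessible of the two free ring-A carbons and should react selectively at low temperature.

Step 5
Reactants: 6 8-bromo-3,5,7,3',4'-penta-O-benzyl-(+)-catechin
Product: 8 8-bromo-3,5,7,3',4'-penta-O-benzyl-(+)-catechin-6-carbaldehyde, via iminium chloride 7 (not isolated)
Conditions: POCl3, DMF, 0 → 60 °C; then aq. NaOAc
Reagents that add atoms: N,N-dimethylformamide, CN(C)C=O; water, O
Why: Vilsmeier–Haack formylation, in which C6 is the only free carbon of the phloroglucinol-type ring A once C8 is blocked and is far more nucleophilic than the catechol-type ring B, the iminium 7 being hydrolysed on work-up.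

Step 6
Reactants: 8 8-bromo-3,5,7,3',4'-penta-O-benzyl-(+)-catechin-6-carbaldehyde; 9 1-[3,4-bis(benzyloxy)phenyl]ethanone
Product: 10 (E)-1-[3,4-bis(benzyloxy)phenyl]-3-(8-bromo-3,5,7,3',4'-penta-O-benzylcatechin-6-yl)prop-2-en-1-one
Conditions: KOH, EtOH/THF, rt
Reagents that add atoms: none
Why: Claisen–Schmidt condensation, in which the enolate of 9 adds to the non-enolisable aldehyde 8 and E1cB loss of water gives the conjugated E-enone.

Step 7
Reactants: 10 (E)-enone
Product: 11 [3,4-bis(benzyloxy)phenyl][(2R,3S)-3-(8-bromo-3,5,7,3',4'-penta-O-benzylcatechin-6-yl)oxiran-2-yl]methanone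
Conditions: poly-L-leucine, urea–H2O2, DBU, THF, rt
Reagents that add atoms: urea–hydrogen peroxide, NC(N)=O.OO
Why: Juliá–Colonna epoxidation (Weitz–Scheffer type), in which hydroperoxide adds to the enone held on the poly-L-leucine helix, a catalyst that delivers the trans (2R,3S)-epoxide on chalcone-type enones and should override the remote stereocenters of the catechin unit.

Step 8
Reactants: 11 trans-(2R,3S)-epoxy ketone
Product: 12 (R)-[3,4-bis(benzyloxy)phenyl][(2S,3S)-3-(8-bromo-3,5,7,3',4'-penta-O-benzylcatechin-6-yl)oxiran-2-yl]methanol (threo)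
Conditions: (R)-Me-CBS oxazaborolidine [(R)-1-methyl-3,3-diphenyltetrahydro-1H,3H-pyrrolo[1,2-c][1,3,2]oxazaborole] (20 mol %), catecholborane, toluene, −78 °C; aq. NaOH work-up
Reagents that add atoms: none
Why: Corey–Bakshi–Shibata reduction, in which the (R)-catalyst binds the ketone with the aryl group as the large substituent and should deliver hydride to the face that gives the (R)-carbinol, i.e. the threo epoxy alcohol, while catecholborane at low temperature spares the epoxide.

Step 9
Reactants: 13 3,5-bis(benzyloxy)phenol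
Product: 14 3,5-bis(benzyloxy)phenyl N-isopropylcarbamate
Conditions: i-PrNCO, Et3N (cat.), CH2Cl2, rt
Reagents that add atoms: isopropyl isocyanate, CC(C)N=C=O
Why: carbamoylation by base-catalysed addition of the phenol to the isocyanate, giving a secondary carbamate that directs metalation and can later be removed under mild base.

Step 10
Reactants: 14 3,5-bis(benzyloxy)phenyl N-isopropylcarbamate
Product: 18 3,5-bis(benzyloxy)-2-(trimethylsilyl)phenyl N-isopropylcarbamate, via N-silyl carbamate 15 (not isolated), via aryllithium 16 (not isolated), via N-silyl C-silyl carbamate 17 (not isolated)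
Conditions: TBSOTf, TMEDA, Et2O, 0 °C → rt; n-BuLi, TMEDA, −78 °C; TMSCl, −78 °C → rt; aq. NaHSO4
Reagents that add atoms: chlorotrimethylsilane, C[Si](C)(C)Cl
Why: directed ortho-metalation, in which N-silylation masks the N–H, n-BuLi/TMEDA lithiates the ring carbon flanked by the carbamate and a benzyloxy group (the two ortho sites are equivalent), and TMSCl quench followed by acidic work-up, which removes the N-silyl group, gives the ortho-silyl carbamate.

Step 11
Reactants: 18 3,5-bis(benzyloxy)-2-(trimethylsilyl)phenyl N-isopropylcarbamate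
Product: 20 3,5-bis(benzyloxy)-2-(trimethylsilyl)phenyl trifluoromethanesulfonate, via silyl phenol 19 (not isolated)
Conditions: DBU, Et2NH, MeCN, 40 °C; then PhNTf2, rt
Reagents that add atoms: N-phenylbis(trifluoromethanesulfonimide), FC(F)(F)S(=O)(=O)N(c1ccccc1)S(=O)(=O)C(F)(F)F
Why: E1cB cleavage of the secondary carbamate (the isopropyl isocyanate is scavenged by Et2NH) frees the phenoxide, which is triflated in the same flask to give the ortho-silylaryl triflate.

Step 12
Reactants: 12 threo epoxy alcohol; 20 3,5-bis(benzyloxy)-2-(trimethylsilyl)phenyl trifluoromethanesulfonate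
Product: 24 5,7,3',4'-tetra-O-benzylepicatechin-(4β→6)-8-bromo-3,5,7,3',4'-penta-O-benzylcatechin, via sodium alkoxide 21 (not isolated), via aryne 22 (not isolated), via aryl anion 23 (not isolated)
Conditions: NaH (1.05 equiv), THF, 0 °C; then 20 (1.2 equiv), CsF, 18-crown-6, THF, 0 °C → rt; aq. NH4Cl
Reagents that add atoms: none
Why: Proposed new method: fluoride converts 20 into 3,5-bis(benzyloxy)benzyne 22, the alkoxide 21 adds through its C2 oxygen to the aryne carbon remote from the flanking benzyloxy group (the future C8a), and the aryl anion 23, centred on the carbon between two oxygens (the future C4a), opens the epoxide at benzylic C4. The closest known reaction type is the aryne insertion annulation in which an O-nucleophile adds and the aryl anion is caught by a tethered electrophile (salicylate to xanthone), together with the aryl-metal opening of aryl epoxides used in chroman synthesis, and the untested element is an epoxide as the internal trap. Ring C closes by a 6-endo-tet epoxide opening. C4 is set by inversion at the (S)-configured epoxide carbon, which gives the 3,4-trans (4β) arrangement, while C2 and C3 keep their C–O bonds and configurations, so the threo epoxy alcohol becomes the 2,3-cis pattern. Three selectivities are needed: regiochemistry of the aryne addition, secured by the inductive effect and ring distortion of the 3-benzyloxy group; 6-endo over 5-exo opening, secured by the 2,4,6-trioxygenated aryl group on C4 that weakens the C4–O bond; and suppression of Payne migration of the epoxide, sought through aprotic conditions, low temperature and a short alkoxide lifetime.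

Step 13
Reactants: 3 (2R,3R,4S)-5,7,3',4'-tetra-O-benzyl-4-(2-ethoxyethoxy)flavan-3-ol; 24 protected (4β→6) dimer
Product: 25 5,7,3',4'-tetra-O-benzylepicatechin-(4β→8)-5,7,3',4'-tetra-O-benzylepicatechin-(4β→6)-8-bromo-3,5,7,3',4'-penta-O-benzylcatechin
Conditions: TMSOTf (0.2 equiv), CH2Cl2, −78 → −40 °C; aq. NaHCO3
Reagents that add atoms: none
Why: Lewis acid-mediated flavan C4 arylation (Friedel–Crafts type), in which TMSOTf ionises the C4 ether of 3 to the ring-A-stabilised cation that should be attacked trans to its 3-OH (4β) by C8 of the middle unit of 24, the site next to the tied-back O1, while C8 of the bottom unit is blocked by bromine.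

Step 14
Reactants: 25 protected trimer
Product: 26 arecatannin B1
Conditions: H2 (1 atm), Pd(OH)2/C, Et3N, THF/MeOH/H2O, rt
Reagents that add atoms: none
Why: catalytic hydrogenolysis should cleave the thirteen benzyl ethers and the aryl C–Br bond under neutral to weakly basic conditions that leave the acid-labile interflavan bonds and all stereocenters untouched.

**Compound list**

1 | (−)-epicatechin, (2R,3R) | Oc1cc(O)c2c(c1)O[C@H](c1ccc(O)c(O)c1)[C@H](O)C2 | starting material
2 | 5,7,3',4'-tetra-O-benzyl-(−)-epicatechin | c1ccccc1COc1cc(OCc3ccccc3)c2c(c1)O[C@H](c1ccc(OCc3ccccc3)c(OCc3ccccc3)c1)[C@H](O)C2 | intermediate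
3 | (2R,3R,4S)-5,7,3',4'-tetra-O-benzyl-4-(2-ethoxyethoxy)flavan-3-ol (4β ether, 3,4-trans) | c1ccccc1COc1cc(OCc3ccccc3)c2c(c1)O[C@H](c1ccc(OCc3ccccc3)c(OCc3ccccc3)c1)[C@H](O)[C@H]2OCCOCC | intermediate
4 | (+)-catechin, (2R,3S) | Oc1cc(O)c2c(c1)O[C@H](c1ccc(O)c(O)c1)[C@@H](O)C2 | starting material
5 | 3,5,7,3',4'-penta-O-benzyl-(+)-catechin | c1ccccc1COc1cc(OCc3ccccc3)c2c(c1)O[C@H](c1ccc(OCc3ccccc3)c(OCc3ccccc3)c1)[C@@H](OCc1ccccc1)C2 | intermediate
6 | 8-bromo-3,5,7,3',4'-penta-O-benzyl-(+)-catechin | c1ccccc1COc1cc(OCc3ccccc3)c2c(c1Br)O[C@H](c1ccc(OCc3ccccc3)c(OCc3ccccc3)c1)[C@@H](OCc1ccccc1)C2 | intermediate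
7 | N,N-dimethyliminium chloride at C6 of 6 (Vilsmeier adduct) | c1ccccc1COc1c(C=[N+](C)C)c(OCc3ccccc3)c2c(c1Br)O[C@H](c1ccc(OCc3ccccc3)c(OCc3ccccc3)c1)[C@@H](OCc1ccccc1)C2.[Cl-] | intermediate
8 | 8-bromo-3,5,7,3',4'-penta-O-benzyl-(+)-catechin-6-carbaldehyde | c1ccccc1COc1c(C=O)c(OCc3ccccc3)c2c(c1Br)O[C@H](c1ccc(OCc3ccccc3)c(OCc3ccccc3)c1)[C@@H](OCc1ccccc1)C2 | intermediate
9 | 1-[3,4-bis(benzyloxy)phenyl]ethanone | CC(=O)c1ccc(OCc2ccccc2)c(OCc2ccccc2)c1 | starting material
10 | (E)-1-[3,4-bis(benzyloxy)phenyl]-3-(8-bromo-3,5,7,3',4'-penta-O-benzylcatechin-6-yl)prop-2-en-1-one | c1ccccc1COc1c(/C=C/C(=O)c3ccc(OCc4ccccc4)c(OCc4ccccc4)c3)c(OCc3ccccc3)c2c(c1Br)O[C@H](c1ccc(OCc3ccccc3)c(OCc3ccccc3)c1)[C@@H](OCc1ccccc1)C2 | intermediate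
11 | [3,4-bis(benzyloxy)phenyl][(2R,3S)-3-(8-bromo-3,5,7,3',4'-penta-O-benzylcatechin-6-yl)oxiran-2-yl]methanone (trans-epoxide) | O=C(c1ccc(OCc2ccccc2)c(OCc2ccccc2)c1)[C@@H]1O[C@H]1c1c(OCc3ccccc3)c2c(c(Br)c1OCc1ccccc1)O[C@H](c1ccc(OCc3ccccc3)c(OCc3ccccc3)c1)[C@@H](OCc1ccccc1)C2 | intermediate
12 | (R)-[3,4-bis(benzyloxy)phenyl][(2S,3S)-3-(8-bromo-3,5,7,3',4'-penta-O-benzylcatechin-6-yl)oxiran-2-yl]methanol (threo, trans-epoxide) | O[C@H](c1ccc(OCc2ccccc2)c(OCc2ccccc2)c1)[C@@H]1O[C@H]1c1c(OCc3ccccc3)c2c(c(Br)c1OCc1ccccc1)O[C@H](c1ccc(OCc3ccccc3)c(OCc3ccccc3)c1)[C@@H](OCc1ccccc1)C2 | intermediate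
13 | 3,5-bis(benzyloxy)phenol | Oc1cc(OCc2ccccc2)cc(OCc2ccccc2)c1 | starting material
14 | 3,5-bis(benzyloxy)phenyl N-isopropylcarbamate | CC(C)NC(=O)Oc1cc(OCc2ccccc2)cc(OCc2ccccc2)c1 | intermediate
15 | 3,5-bis(benzyloxy)phenyl N-(tert-butyldimethylsilyl)-N-isopropylcarbamate | CC(C)N(C(=O)Oc1cc(OCc2ccccc2)cc(OCc2ccccc2)c1)[Si](C)(C)C(C)(C)C | intermediate
16 | 2-lithio derivative of 15 | CC(C)N(C(=O)Oc1cc(OCc2ccccc2)cc(OCc2ccccc2)c1[Li])[Si](C)(C)C(C)(C)C | intermediate
17 | 3,5-bis(benzyloxy)-2-(trimethylsilyl)phenyl N-(tert-butyldimethylsilyl)-N-isopropylcarbamate | CC(C)N(C(=O)Oc1cc(OCc2ccccc2)cc(OCc2ccccc2)c1[Si](C)(C)C)[Si](C)(C)C(C)(C)C | intermediate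
18 | 3,5-bis(benzyloxy)-2-(trimethylsilyl)phenyl N-isopropylcarbamate | CC(C)NC(=O)Oc1cc(OCc2ccccc2)cc(OCc2ccccc2)c1[Si](C)(C)C | intermediate
19 | 3,5-bis(benzyloxy)-2-(trimethylsilyl)phenol | Oc1cc(OCc2ccccc2)cc(OCc2ccccc2)c1[Si](C)(C)C | intermediate
20 | 3,5-bis(benzyloxy)-2-(trimethylsilyl)phenyl trifluoromethanesulfonate | C[Si](C)(C)c1c(OCc2ccccc2)cc(OCc2ccccc2)cc1OS(=O)(=O)C(F)(F)F | intermediate
21 | sodium alkoxide of 12 | [Na+].[O-][C@H](c1ccc(OCc2ccccc2)c(OCc2ccccc2)c1)[C@@H]1O[C@H]1c1c(OCc3ccccc3)c2c(c(Br)c1OCc1ccccc1)O[C@H](c1ccc(OCc3ccccc3)c(OCc3ccccc3)c1)[C@@H](OCc1ccccc1)C2 | intermediate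
22 | 3,5-bis(benzyloxy)benzyne | C1#CC(OCc2ccccc2)=CC(OCc2ccccc2)=C1 | intermediate
23 | sodium 2-aryloxy-4,6-bis(benzyloxy)phenyl anion (O-arylated 12, carbanion at the future C4a) | [Na+].[c-]1c(OCc2ccccc2)cc(OCc2ccccc2)cc1O[C@H](c1ccc(OCc2ccccc2)c(OCc2ccccc2)c1)[C@@H]1O[C@H]1c1c(OCc3ccccc3)c2c(c(Br)c1OCc1ccccc1)O[C@H](c1ccc(OCc3ccccc3)c(OCc3ccccc3)c1)[C@@H](OCc1ccccc1)C2 | intermediate
24 | 5,7,3',4'-tetra-O-benzylepicatechin-(4β→6)-8-bromo-3,5,7,3',4'-penta-O-benzylcatechin (free 3-OH on the epicatechin unit) | c1ccccc1COc1cc(OCc3ccccc3)c2c(c1)O[C@H](c1ccc(OCc3ccccc3)c(OCc3ccccc3)c1)[C@H](O)[C@H]2c1c(OCc3ccccc3)c2c(c(Br)c1OCc1ccccc1)O[C@H](c1ccc(OCc3ccccc3)c(OCc3ccccc3)c1)[C@@H](OCc1ccccc1)C2 | intermediate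
25 | 5,7,3',4'-tetra-O-benzylepicatechin-(4β→8)-5,7,3',4'-tetra-O-benzylepicatechin-(4β→6)-8-bromo-3,5,7,3',4'-penta-O-benzylcatechin | c1ccccc1COc1cc(OCc3ccccc3)c2c(c1)O[C@H](c1ccc(OCc3ccccc3)c(OCc3ccccc3)c1)[C@H](O)[C@H]2c1c(OCc3ccccc3)cc(OCc3ccccc3)c2c1O[C@H](c1ccc(OCc3ccccc3)c(OCc3ccccc3)c1)[C@H](O)[C@H]2c1c(OCc3ccccc3)c2c(c(Br)c1OCc1ccccc1)O[C@H](c1ccc(OCc3ccccc3)c(OCc3ccccc3)c1)[C@@H](OCc1ccccc1)C2 | intermediate
26 | arecatannin B1, epicatechin-(4β→8)-epicatechin-(4β→6)-catechin | Oc1cc(O)c2c(c1)O[C@H](c1ccc(O)c(O)c1)[C@H](O)[C@H]2c1c(O)cc(O)c2c1O[C@H](c1ccc(O)c(O)c1)[C@H](O)[C@H]2c1c(O)cc2c(c1O)C[C@H](O)[C@@H](c1ccc(O)c(O)c1)O2 | target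

**Step count and risks**

Total step count: 14. Longest linear sequence: 9 steps (steps 3, 4, 5, 6, 7, 8, 12, 13, 14, from (+)-catechin).

Steps most likely to fail:

Step 12 (proposed new method). The epoxide may migrate to the neighbouring alkoxide (Payne rearrangement) before O-arylation. The aryl anion may be protonated or may open the epoxide in the 5-exo mode. The alkoxide may also take the sulfonyl group from the aryl triflate. The fallback uses known chemistry and gives up the annulation: it sets out from compounds 3 and 6 and comes back to the route at compound 24. TMSOTf in CH2Cl2 at −78 °C ionises the C4 ether of 3, and the 8-bromo nucleophile 6, whose only free ring-A carbon is C6, is alkylated there trans to the 3-OH of the electrophile. This gives 24 itself, so the fallback makes no new compound (F0).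

Step 7. Conjugate addition of hydroperoxide to the electron-rich, doubly ortho-substituted enone may be slow, facial control by the polypeptide may be poor, and the electron-rich benzylic epoxide may open under the reaction conditions. The fallback builds the epoxide by C–C bond formation instead of oxidising the enone: it sets out from compounds 8 and 9 and comes back at compound 11. Ketone 9 is chlorinated at the methyl group (CuCl2, LiCl, DMF, 80 °C) to 2-chloro-1-[3,4-bis(benzyloxy)phenyl]ethanone F1. A Darzens condensation of F1 with aldehyde 8 under phase-transfer conditions (cinchona-derived quaternary ammonium salt, LiOH, n-Bu2O, rt) should then give the trans-epoxy ketone 11. The undesired trans diastereomer should be separable by chromatography because the catechin unit is enantiopure.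

Step 8. The intrinsic bias of the epoxy ketone (hydride attack on the s-cis conformer from the side of the epoxide oxygen) may override catalyst control and give the erythro epimer, and the borane may open the epoxide reductively. The fallback uses that bias instead of fighting it: it sets out from compound 11 and comes back at compound 12. Chelation-controlled reduction (Zn(BH4)2, Et2O, −20 °C) should give the erythro (S)-configured epoxy alcohol F2. Mitsunobu inversion with 4-nitrobenzoic acid (PPh3, DIAD, THF, 0 °C) gives the threo 4-nitrobenzoate F3, and methanolysis (K2CO3, MeOH, 0 °C) releases 12.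

Further compounds
F0 | step 12 | none | none
F1 | step 7 | 2-chloro-1-[3,4-bis(benzyloxy)phenyl]ethanone | O=C(CCl)c1ccc(OCc2ccccc2)c(OCc2ccccc2)c1
F2 | step 8 | (S)-[3,4-bis(benzyloxy)phenyl][(2S,3S)-3-(8-bromo-3,5,7,3',4'-penta-O-benzylcatechin-6-yl)oxiran-2-yl]methanol (erythro) | O[C@@H](c1ccc(OCc2ccccc2)c(OCc2ccccc2)c1)[C@@H]1O[C@H]1c1c(OCc3ccccc3)c2c(c(Br)c1OCc1ccccc1)O[C@H](c1ccc(OCc3ccccc3)c(OCc3ccccc3)c1)[C@@H](OCc1ccccc1)C2
F3 | step 8 | (R)-[3,4-bis(benzyloxy)phenyl][(2R,3S)-3-(8-bromo-3,5,7,3',4'-penta-O-benzylcatechin-6-yl)oxiran-2-yl]methyl 4-nitrobenzoate (threo) | O=C(c1ccc(cc1)[N+](=O)[O-])O[C@H](c1ccc(OCc2ccccc2)c(OCc2ccccc2)c1)[C@@H]1O[C@H]1c1c(OCc3ccccc3)c2c(c(Br)c1OCc1ccccc1)O[C@H](c1ccc(OCc3ccccc3)c(OCc3ccccc3)c1)[C@@H](OCc1ccccc1)C2
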